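**Plan**

- Retrosynthesis: the three phenols come from benzyl ethers and the ring C ketone from a benzylic alcohol held in an acetonide. The lactone is cut at O1–C2 and C2–C3, which removes C2 as carbon monoxide and leaves homoallylic alcohol 25. Alcohol 25 is cut at the ring B–vinyl bond into alcohol 9 and aryl bromide 24.
- Alcohol 9 is cut at the C4–CH2(ring A) bond (auxiliary-controlled alkylation of a crotonyl dienolate). Bromide 24 is cut between the ring B-bearing carbon and the ring C carbinol carbon (auxiliary-controlled aldol of a ring B arylacetyl imide).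
- Enabling feature: the lactone carbonyl C2 is a single carbon bonded only to C3 and to ring oxygen O1. It can therefore enter as CO between the styrenyl carbon (future C3) and the C5 hydroxyl of an open chain that already holds C3, C4, C5 and both benzyl groups.
- Forward: the ring A chain (steps 1–4) and the ring B/ring C fragment (steps 5–13) are joined by a Heck reaction (step 14). Hydroformylation closes the lactone ring, the only permanent ring made (step 15). Oxidation, acetonide removal, benzylic oxidation and hydrogenolysis finish the route (steps 16–19).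
- Stereochemistry: C4 comes from an Evans alkylation and the ketol carbon from an Evans syn-aldol, both with (R)-4-benzyl-2-oxazolidinone. C3 comes from C4 in the chelated hydroformylation, backed by base equilibration to the trans lactone. The ketol carbon stays a non-enolisable sp3 centre inside the dioxane until the last two, neutral steps.

Key step: step 15

Remark: the lactone is numbered O1, C2 (carbonyl), C3, C4, C5; ring A is the aryl ring of the C4 benzyl group, ring B the 1,3,4,5-tetrasubstituted ring of the C3 benzyl group, ring C the aryl ketone ring; Ar stands for 4-(benzyloxy)-3-methoxyphenyl; compounds 1 and 19 (O-benzylated vanillin derivatives) are taken as purchased.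

**Route**

Step 1
Reactants: 1 4-(benzyloxy)-3-methoxybenzyl alcohol
Product: 2 4-(benzyloxy)-3-methoxybenzyl bromide
Conditions: PBr3, Et2O, 0 °C
Reagents that add atoms: phosphorus tribromide, BrP(Br)Br
Why: Bromination of an electron-rich benzylic alcohol with PBr3 is a standard substitution that runs cold and leaves the aryl benzyl ether untouched, the bromide being used at once.

Step 2
Reactants: 3 (R)-4-benzyl-2-oxazolidinone; 4 crotonyl chloride ((E)-but-2-enoyl chloride)
Product: 6 (R)-4-benzyl-3-[(E)-but-2-enoyl]oxazolidin-2-one, via lithium oxazolidinide 5 (not isolated)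
Conditions: n-BuLi, THF, −78 °C; then 4, −78 to 0 °C
Reagents that add atoms: none
Why: Evans N-acylation of the lithiated oxazolidinone with an acid chloride is fast at low temperature and keeps the (E)-alkene.

Step 3
Reactants: 6 (R)-4-benzyl-3-[(E)-but-2-enoyl]oxazolidin-2-one; 2 4-(benzyloxy)-3-methoxybenzyl bromide
Product: 8 (R)-4-benzyl-3-[(R)-2-(4-benzyloxy-3-methoxybenzyl)but-3-enoyl]oxazolidin-2-one, via sodium dienolate 7 (not isolated)
Conditions: NaN(SiMe3)2, THF, −78 °C; then 2, −78 to −40 °C
Reagents that add atoms: none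
Why: In this Evans deconjugative alkylation the base removes a γ-proton to give the sodium-chelated (Z)-dienolate, which reacts at the α-carbon with the benzylic bromide on the face opposite the auxiliary's benzyl group and so sets the (R) centre that becomes C4.

Step 4
Reactants: 8 (R)-4-benzyl-3-[(R)-2-(4-benzyloxy-3-methoxybenzyl)but-3-enoyl]oxazolidin-2-one
Product: 9 (R)-2-[4-(benzyloxy)-3-methoxybenzyl]but-3-en-1-ol
Conditions: LiBH4, H2O (1 equiv), Et2O, 0 °C
Reagents that add atoms: none
Why: Reductive cleavage of the imide with LiBH4 should give the primary alcohol without touching the alkene or the α-centre and returns the auxiliary.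

Step 5
Reactants: 10 4-bromo-2-methoxyphenol; 11 allyl bromide
Product: 12 1-(allyloxy)-4-bromo-2-methoxybenzene
Conditions: K2CO3, acetone, reflux
Reagents that add atoms: none
Why: Williamson ether synthesis of a phenoxide with a reactive allylic halide.

Step 6
Reactants: 12 1-(allyloxy)-4-bromo-2-methoxybenzene
Product: 13 2-allyl-4-bromo-6-methoxyphenol
Conditions: N,N-diethylaniline, 200 °C
Reagents that add atoms: none
Why: The aromatic Claisen rearrangement (a [3,3]-sigmatropic shift followed by tautomerisation) places the allyl group on the only free ortho carbon, because the other ortho position carries the methoxy group.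

Step 7
Reactants: 13 2-allyl-4-bromo-6-methoxyphenol
Product: 14 1-allyl-2-(benzyloxy)-5-bromo-3-methoxybenzene
Conditions: BnBr, K2CO3, DMF, 50 °C
Reagents that add atoms: benzyl bromide, BrCc1ccccc1
Why: Williamson benzylation in a dipolar aprotic solvent masks the hindered phenol for the enolate and metal-catalysed steps that follow.

Step 8
Reactants: 14 1-allyl-2-(benzyloxy)-5-bromo-3-methoxybenzene
Product: 15 [2-(benzyloxy)-5-bromo-3-methoxyphenyl]acetaldehyde
Conditions: OsO4 (cat.), NaIO4, 2,6-lutidine, dioxane/H2O, rt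
Reagents that add atoms: sodium periodate, [Na+].[O-]I(=O)(=O)=O (oxygen relayed by catalytic osmium tetroxide, O=[Os](=O)(=O)=O)
Why: The Lemieux–Johnson oxidation (osmylation of the terminal alkene and periodate cleavage of the diol) shortens the allyl group by one carbon while the aryl bromide and ethers are inert, the aldehyde being carried on crude.

Step 9
Reactants: 15 [2-(benzyloxy)-5-bromo-3-methoxyphenyl]acetaldehyde
Product: 16 [2-(benzyloxy)-5-bromo-3-methoxyphenyl]acetic acid
Conditions: NaClO2, NaH2PO4, 2-methyl-2-butene, t-BuOH/H2O, 0 °C to rt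
Reagents that add atoms: sodium chlorite, [Na+].[O-]Cl=O
Why: The Pinnick oxidation converts the sensitive aldehyde to the acid under buffered conditions, the alkene scavenger removing hypochlorous acid before it can chlorinate the arene.

Step 10
Reactants: 16 [2-(benzyloxy)-5-bromo-3-methoxyphenyl]acetic acid; 3 (R)-4-benzyl-2-oxazolidinone
Product: 18 (R)-4-benzyl-3-{[2-(benzyloxy)-5-bromo-3-methoxyphenyl]acetyl}oxazolidin-2-one, via mixed pivalic anhydride 17 (not isolated)
Conditions: PivCl, Et3N, THF, −20 to 0 °C; then 3, LiCl, rt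
Reagents that add atoms: none
Why: Mixed-anhydride N-acylation of the oxazolidinone in the presence of LiCl takes place at the less hindered arylacetyl carbonyl and avoids an acid chloride.

Step 11
Reactants: 18 (R)-4-benzyl-3-{[2-(benzyloxy)-5-bromo-3-methoxyphenyl]acetyl}oxazolidin-2-one; 19 4-(benzyloxy)-3-methoxybenzaldehyde
Product: 22 (R)-4-benzyl-3-[(2R,3R)-2-(2-benzyloxy-5-bromo-3-methoxyphenyl)-3-(4-benzyloxy-3-methoxyphenyl)-3-hydroxypropanoyl]oxazolidin-2-one, via boron enolate 20 (not isolated), via boron aldolate 21 (not isolated)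
Conditions: Bu2BOTf, i-Pr2NEt, CH2Cl2, −78 to 0 °C; then 19, −78 to 0 °C; then pH 7 buffer, MeOH, H2O2, 0 °C
Reagents that add atoms: none
Why: In this Evans syn-aldol reaction the (Z)-boron enolate adds to the aldehyde through a closed Zimmerman–Traxler chair with the auxiliary carbonyl turned away from the boron, so the auxiliary fixes both the ring B-bearing carbon (the future ketol carbon) and the carbinol carbon in a syn relationship.

Step 12
Reactants: 22 syn-aldol imide
Product: 23 (1R,2S)-2-[2-(benzyloxy)-5-bromo-3-methoxyphenyl]-1-[4-(benzyloxy)-3-methoxyphenyl]propane-1,3-diol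
Conditions: LiBH4, MeOH (1 equiv), THF, 0 °C
Reagents that add atoms: none
Why: Reductive removal of the auxiliary with LiBH4 gives the 1,3-diol, leaves the aryl bromide alone and turns the acidic imide α-carbon into a centre with no adjacent carbonyl.

Step 13
Reactants: 23 (1R,2S)-diol
Product: 24 (4R,5S)-5-[2-(benzyloxy)-5-bromo-3-methoxyphenyl]-4-[4-(benzyloxy)-3-methoxyphenyl]-2,2-dimethyl-1,3-dioxane
Conditions: Me2C(OMe)2, PPTS (cat.), CH2Cl2, rt
Reagents that add atoms: 2,2-dimethoxypropane, COC(C)(C)OC
Why: Acid-catalysed transacetalisation closes the six-membered acetonide (4,5-cis), which hides both hydroxyls from the phosphinite exchange of step 15 and holds the ring B-bearing carbon as a non-enolisable sp3 centre.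

Step 14
Reactants: 24 aryl bromide acetonide; 9 (R)-2-[4-(benzyloxy)-3-methoxybenzyl]but-3-en-1-ol
Product: 25 (R,E)-2-[4-(benzyloxy)-3-methoxybenzyl]-4-{4-(benzyloxy)-3-methoxy-5-[(4R,5S)-4-Ar-2,2-dimethyl-1,3-dioxan-5-yl]phenyl}but-3-en-1-ol
Conditions: Pd2(dba)3 (cat.), [HP(t-Bu)3]BF4 (cat.), Cy2NMe, dioxane, 70 °C
Reagents that add atoms: none
Why: In this Heck reaction zerovalent palladium carrying the bulky electron-rich phosphine inserts into the electron-rich aryl bromide, the aryl group adds to the terminal alkene carbon and β-hydride elimination toward the benzylic hydrogen gives the conjugated (E)-styrene, with the free hydroxyl and the allylic centre untouched under the mild amine base.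

Step 15
Reactants: 25 homoallylic alcohol with the (E)-styrenyl alkene
Product: 27 (3R,4R)-4-[4-(benzyloxy)-3-methoxybenzyl]-3-{4-(benzyloxy)-3-methoxy-5-[(4R,5S)-4-Ar-2,2-dimethyl-1,3-dioxan-5-yl]benzyl}tetrahydrofuran-2-ol (both C2 epimers), via hydroxy aldehyde 26 (not isolated)
Conditions: Rh(acac)(CO)2 (cat.), Ph2POMe (cat.), CO/H2 (1:1, 40 bar), 4 Å MS, THF, 50 °C
Reagents that add atoms: carbon monoxide, [C-]#[O+]
Why: Ph2POMe exchanges its methoxy group for the C5 hydroxyl of 25 (the sieves take up methanol), so the rhodium hydride (monovalent rhodium) bound to that phosphinite is delivered within the molecule: hydride goes to the benzylic alkene carbon and rhodium to the nearer carbon, the future C3, through a six-membered Rh–C–C–C–O–P chelate, CO inserts into the Rh–C3 bond with retention, hydrogenolysis of the acyl gives the aldehyde and phosphinite exchange releases hydroxy aldehyde 26. The closest known reaction type is the hydroformylation of acyclic homoallylic alcohols, including 1,2-disubstituted alkenes, directed by catalytic, reversibly bound phosphinite ligands, which gives γ-lactols that are oxidised to γ-butyrolactones. The lactone ring closes by 5-exo-trig addition of the C5 hydroxyl to the new formyl carbon C2, giving the lactol as both C2 epimers, which converge on oxidation. The new C3 stereocentre is controlled by the existing C4 centre, since in the chair-like chelate the C4 benzyl group and the developing C3 benzyl group should both sit pseudo-equatorial, which leads to the trans (3R,4R) arrangement. The step needs regioselectivity against the innate benzylic formylation of styrenes, which would end in a six-membered lactol, and the short phosphinite tether secures it because rhodium at the benzylic carbon would require a seven-membered chelate; it also needs hydroformylation to outrun hydrogenation and isomerisation of the alkene, which CO pressure and moderate temperature favour.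

Step 16
Reactants: 27 γ-lactol
Product: 28 (3R,4R)-4-[4-(benzyloxy)-3-methoxybenzyl]-3-{4-(benzyloxy)-3-methoxy-5-[(4R,5S)-4-Ar-2,2-dimethyl-1,3-dioxan-5-yl]benzyl}dihydrofuran-2(3H)-one
Conditions: nPr4N[RuO4] (cat.), NMO, 4 Å MS, CH2Cl2, rt; then DBU, toluene, 50 °C
Reagents that add atoms: none
Why: Perruthenate-catalysed oxidation with NMO converts both lactol epimers into the same γ-lactone, and the DBU treatment equilibrates the enolisable C3 centre so that any cis isomer ends as the thermodynamically preferred trans-3,4-dibenzyl lactone, while C4 and the dioxane centres are not acidic and stay fixed.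

Step 17
Reactants: 28 lactone acetonide
Product: 29 (3R,4R)-4-[4-(benzyloxy)-3-methoxybenzyl]-3-{4-(benzyloxy)-3-[(1R,2S)-1-Ar-1,3-dihydroxypropan-2-yl]-5-methoxybenzyl}dihydrofuran-2(3H)-one
Conditions: AcOH/H2O/THF, 40 °C
Reagents that add atoms: none
Why: Mild aqueous acid hydrolyses the acetonide while the lactone and benzyl ethers survive, and the configuration of the carbinol carbon is of no consequence because it becomes the ketone in the next step.

Step 18
Reactants: 29 diol lactone
Product: 30 (3R,4R)-4-[4-(benzyloxy)-3-methoxybenzyl]-3-{4-(benzyloxy)-3-[(S)-1-Ar-3-hydroxy-1-oxopropan-2-yl]-5-methoxybenzyl}dihydrofuran-2(3H)-one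
Conditions: DDQ, 1,4-dioxane, rt
Reagents that add atoms: none
Why: DDQ dehydrogenation of electron-rich benzylic alcohols should take place by hydride abstraction at the carbinol carbon para to the benzyloxy group much faster than at the primary alcohol or the benzylic methylene groups, and the neutral medium leaves the newly enolisable α-aryl centre in its (S) configuration.

Step 19
Reactants: 30 tri-O-benzyl ketol
Product: 31 (3R,4R)-3-{4-hydroxy-3-[(S)-3-hydroxy-1-(4-hydroxy-3-methoxyphenyl)-1-oxopropan-2-yl]-5-methoxybenzyl}-4-(4-hydroxy-3-methoxybenzyl)dihydrofuran-2(3H)-one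
Conditions: H2 (1 atm), Pd/C, EtOAc/THF, rt
Reagents that add atoms: none
Why: Catalytic hydrogenolysis cleaves the three aryl benzyl ethers under neutral conditions, which avoids base-induced epimerisation or β-elimination of the ketol and acid-induced cyclodehydration to a benzofuran, while the electron-rich aryl ketone is reduced far more slowly than the benzyl ethers are cleaved.

**Compound list**

1 | 4-(benzyloxy)-3-methoxybenzyl alcohol | COc1cc(CO)ccc1OCc1ccccc1 | starting material
2 | 4-(benzyloxy)-3-methoxybenzyl bromide | COc1cc(CBr)ccc1OCc1ccccc1 | intermediate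
3 | (R)-4-benzyl-2-oxazolidinone | O=C1N[C@H](Cc2ccccc2)CO1 | starting material
4 | crotonyl chloride, (E)-but-2-enoyl chloride | C/C=C/C(=O)Cl | starting material
5 | lithium salt of 3 (N-lithio oxazolidinone, not isolated) | [Li]N1[C@H](Cc2ccccc2)COC1=O | intermediate
6 | (R)-4-benzyl-3-[(E)-but-2-enoyl]oxazolidin-2-one | C/C=C/C(=O)N1[C@H](Cc2ccccc2)COC1=O | intermediate
7 | sodium (Z)-dienolate of 6 (not isolated) | C=C/C=C(\O[Na])N1[C@H](Cc2ccccc2)COC1=O | intermediate
8 | (R)-4-benzyl-3-[(R)-2-(4-benzyloxy-3-methoxybenzyl)but-3-enoyl]oxazolidin-2-one | C=C[C@@H](Cc1ccc(OCc2ccccc2)c(OC)c1)C(=O)N1[C@H](Cc2ccccc2)COC1=O | intermediate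
9 | (R)-2-[4-(benzyloxy)-3-methoxybenzyl]but-3-en-1-ol | C=C[C@@H](Cc1ccc(OCc2ccccc2)c(OC)c1)CO | intermediate
10 | 4-bromo-2-methoxyphenol | COc1cc(Br)ccc1O | starting material
11 | allyl bromide | C=CCBr | starting material
12 | 1-(allyloxy)-4-bromo-2-methoxybenzene | COc1cc(Br)ccc1OCC=C | intermediate
13 | 2-allyl-4-bromo-6-methoxyphenol | COc1cc(Br)cc(CC=C)c1O | intermediate
14 | 1-allyl-2-(benzyloxy)-5-bromo-3-methoxybenzene | COc1cc(Br)cc(CC=C)c1OCc1ccccc1 | intermediate
15 | [2-(benzyloxy)-5-bromo-3-methoxyphenyl]acetaldehyde | COc1cc(Br)cc(CC=O)c1OCc1ccccc1 | intermediate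
16 | [2-(benzyloxy)-5-bromo-3-methoxyphenyl]acetic acid | COc1cc(Br)cc(CC(=O)O)c1OCc1ccccc1 | intermediate
17 | mixed anhydride of 16 with pivalic acid (not isolated) | COc1cc(Br)cc(CC(=O)OC(=O)C(C)(C)C)c1OCc1ccccc1 | intermediate
18 | (R)-4-benzyl-3-{[2-(benzyloxy)-5-bromo-3-methoxyphenyl]acetyl}oxazolidin-2-one | COc1cc(Br)cc(CC(=O)N2[C@H](Cc3ccccc3)COC2=O)c1OCc1ccccc1 | intermediate
19 | 4-(benzyloxy)-3-methoxybenzaldehyde | COc1cc(C=O)ccc1OCc1ccccc1 | starting material
20 | dibutylboron (Z)-enolate of 18 (not isolated) | COc1cc(Br)cc(/C=C(\OB(CCCC)CCCC)N2[C@H](Cc3ccccc3)COC2=O)c1OCc1ccccc1 | intermediate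
21 | O-dibutylboryl aldolate of 22 (not isolated) | COc1cc(Br)cc([C@@H](C(=O)N2[C@H](Cc3ccccc3)COC2=O)[C@@H](OB(CCCC)CCCC)c2ccc(OCc3ccccc3)c(OC)c2)c1OCc1ccccc1 | intermediate
22 | (R)-4-benzyl-3-[(2R,3R)-2-(2-benzyloxy-5-bromo-3-methoxyphenyl)-3-(4-benzyloxy-3-methoxyphenyl)-3-hydroxypropanoyl]oxazolidin-2-one | COc1cc(Br)cc([C@@H](C(=O)N2[C@H](Cc3ccccc3)COC2=O)[C@@H](O)c2ccc(OCc3ccccc3)c(OC)c2)c1OCc1ccccc1 | intermediate
23 | (1R,2S)-2-[2-(benzyloxy)-5-bromo-3-methoxyphenyl]-1-[4-(benzyloxy)-3-methoxyphenyl]propane-1,3-diol | COc1cc(Br)cc([C@@H](CO)[C@@H](O)c2ccc(OCc3ccccc3)c(OC)c2)c1OCc1ccccc1 | intermediate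
24 | (4R,5S)-5-[2-(benzyloxy)-5-bromo-3-methoxyphenyl]-4-[4-(benzyloxy)-3-methoxyphenyl]-2,2-dimethyl-1,3-dioxane | COc1cc(Br)cc([C@H]2COC(C)(C)O[C@H]2c2ccc(OCc3ccccc3)c(OC)c2)c1OCc1ccccc1 | intermediate
25 | (R,E)-2-[4-(benzyloxy)-3-methoxybenzyl]-4-{4-(benzyloxy)-3-methoxy-5-[(4R,5S)-4-Ar-2,2-dimethyl-1,3-dioxan-5-yl]phenyl}but-3-en-1-ol | COc1cc(C[C@@H](CO)/C=C/c2cc(OC)c(OCc3ccccc3)c([C@H]5COC(C)(C)O[C@H]5c3ccc(OCc4ccccc4)c(OC)c3)c2)ccc1OCc1ccccc1 | intermediate
26 | (2R,3R)-2-{4-(benzyloxy)-3-methoxy-5-[(4R,5S)-4-Ar-2,2-dimethyl-1,3-dioxan-5-yl]benzyl}-3-(hydroxymethyl)-4-[4-(benzyloxy)-3-methoxyphenyl]butanal (not isolated) | COc1cc(C[C@@H](CO)[C@H](C=O)Cc2cc(OC)c(OCc3ccccc3)c([C@H]5COC(C)(C)O[C@H]5c3ccc(OCc4ccccc4)c(OC)c3)c2)ccc1OCc1ccccc1 | intermediate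
27 | (3R,4R)-4-[4-(benzyloxy)-3-methoxybenzyl]-3-{4-(benzyloxy)-3-methoxy-5-[(4R,5S)-4-Ar-2,2-dimethyl-1,3-dioxan-5-yl]benzyl}tetrahydrofuran-2-ol, both C2 epimers | COc1cc(C[C@H]2COC(O)[C@@H]2Cc2cc(OC)c(OCc3ccccc3)c([C@H]5COC(C)(C)O[C@H]5c3ccc(OCc4ccccc4)c(OC)c3)c2)ccc1OCc1ccccc1 | intermediate
28 | (3R,4R)-4-[4-(benzyloxy)-3-methoxybenzyl]-3-{4-(benzyloxy)-3-methoxy-5-[(4R,5S)-4-Ar-2,2-dimethyl-1,3-dioxan-5-yl]benzyl}dihydrofuran-2(3H)-one | COc1cc(C[C@H]2COC(=O)[C@@H]2Cc2cc(OC)c(OCc3ccccc3)c([C@H]5COC(C)(C)O[C@H]5c3ccc(OCc4ccccc4)c(OC)c3)c2)ccc1OCc1ccccc1 | intermediate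
29 | (3R,4R)-4-[4-(benzyloxy)-3-methoxybenzyl]-3-{4-(benzyloxy)-3-[(1R,2S)-1-Ar-1,3-dihydroxypropan-2-yl]-5-methoxybenzyl}dihydrofuran-2(3H)-one | COc1cc(C[C@H]2COC(=O)[C@@H]2Cc2cc(OC)c(OCc3ccccc3)c([C@@H](CO)[C@@H](O)c3ccc(OCc4ccccc4)c(OC)c3)c2)ccc1OCc1ccccc1 | intermediate
30 | (3R,4R)-4-[4-(benzyloxy)-3-methoxybenzyl]-3-{4-(benzyloxy)-3-[(S)-1-Ar-3-hydroxy-1-oxopropan-2-yl]-5-methoxybenzyl}dihydrofuran-2(3H)-one | COc1cc(C[C@H]2COC(=O)[C@@H]2Cc2cc(OC)c(OCc3ccccc3)c([C@@H](CO)C(=O)c3ccc(OCc4ccccc4)c(OC)c3)c2)ccc1OCc1ccccc1 | intermediate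
31 | (3R,4R)-3-{4-hydroxy-3-[(S)-3-hydroxy-1-(4-hydroxy-3-methoxyphenyl)-1-oxopropan-2-yl]-5-methoxybenzyl}-4-(4-hydroxy-3-methoxybenzyl)dihydrofuran-2(3H)-one | COc1cc(C[C@H]2COC(=O)[C@@H]2Cc2cc(OC)c(O)c([C@@H](CO)C(=O)c3ccc(O)c(OC)c3)c2)ccc1O | target

**Step count**

Total: 19 steps. Longest linear sequence: 15 steps (steps 5–19, from 4-bromo-2-methoxyphenol 10).

**Steps most likely to fail**

1. Step 15. Rhodium may add at the benzylic carbon (the innate regiochemistry of styrenes), the hindered internal alkene may turn over slowly, or hydrogenation of the alkene may compete. The fallback sets out from 25. Phosgene and pyridine (THF, 0 °C) would convert the hydroxyl into the chloroformate of 25 F1, and PhSeH with pyridine would turn this into the Se-phenyl selenocarbonate of 25 F2. Bu3SnH and AIBN in benzene at 80 °C would then generate the alkoxycarbonyl radical, which closes 5-exo-trig onto the styrene carbon nearer the oxygen; the benzylic radical so formed takes hydrogen from the stannane. After the DBU treatment of step 16 this gives lactone 28, where the route is rejoined, lactol 27 being bypassed. The same C2–C3 bond forms, but O1–C2 is made first and the regiochemistry is fixed by ring size and by the benzylic radical.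

2. Step 18. Hydride abstraction at the para-alkoxy benzylic methylene groups of the lactone may compete with oxidation of the carbinol, or conversion may stall. The fallback sets out from 29. TBSCl and imidazole (DMF, 0 °C) would silylate the primary hydroxyl selectively to the primary tert-butyldimethylsilyl ether of 29 F3. Dess–Martin periodinane with NaHCO3 in CH2Cl2 would oxidise the remaining benzylic alcohol to the silyl-protected ketol F4. HF·pyridine in THF at 0 °C would remove the silyl group under non-basic conditions and return the route at 30.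

3. Step 14. Re-addition of palladium hydride may move the double bond out of conjugation toward the allylic C4 centre, with loss of the alkene position and possibly of the C4 configuration, or the electron-rich bromide may react sluggishly. The fallback sets out from 24. Suzuki–Miyaura coupling with vinylboronic acid pinacol ester (PdCl2(dppf), K2CO3, dioxane/H2O, 80 °C) would give the ring B styrene F5. Cross-metathesis of this styrene with alkene 9 (second-generation Grubbs catalyst, CH2Cl2, 40 °C), with loss of ethylene, would give the (E)-alkene 25, where the route is rejoined.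

Further compounds
F1 | step 15 | chloroformate of 25, (R,E)-2-[4-(benzyloxy)-3-methoxybenzyl]-4-aryl-but-3-enyl carbonochloridate | COc1cc(C[C@@H](COC(=O)Cl)/C=C/c2cc(OC)c(OCc3ccccc3)c([C@H]5COC(C)(C)O[C@H]5c3ccc(OCc4ccccc4)c(OC)c3)c2)ccc1OCc1ccccc1
F2 | step 15 | Se-phenyl selenocarbonate of 25 | COc1cc(C[C@@H](COC(=O)[Se]c6ccccc6)/C=C/c2cc(OC)c(OCc3ccccc3)c([C@H]5COC(C)(C)O[C@H]5c3ccc(OCc4ccccc4)c(OC)c3)c2)ccc1OCc1ccccc1
F3 | step 18 | primary tert-butyldimethylsilyl ether of 29 | COc1cc(C[C@H]2COC(=O)[C@@H]2Cc2cc(OC)c(OCc3ccccc3)c([C@@H](CO[Si](C)(C)C(C)(C)C)[C@@H](O)c3ccc(OCc4ccccc4)c(OC)c3)c2)ccc1OCc1ccccc1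
F4 | step 18 | tert-butyldimethylsilyl ether of ketol 30 | COc1cc(C[C@H]2COC(=O)[C@@H]2Cc2cc(OC)c(OCc3ccccc3)c([C@@H](CO[Si](C)(C)C(C)(C)C)C(=O)c3ccc(OCc4ccccc4)c(OC)c3)c2)ccc1OCc1ccccc1
F5 | step 14 | (4R,5S)-5-[2-(benzyloxy)-3-methoxy-5-vinylphenyl]-4-[4-(benzyloxy)-3-methoxyphenyl]-2,2-dimethyl-1,3-dioxane | COc1cc(C=C)cc([C@H]2COC(C)(C)O[C@H]2c2ccc(OCc3ccccc3)c(OC)c2)c1OCc1ccccc1
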